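# Selaginellin F by Robinson annulation to ring A and late aromatisation

## The problem

Selaginellin F (27) is built around ring A, a benzene whose four contiguous carbons C5, C6, C1 and C2 carry, in this order, CH2OH, a (4-hydroxyphenyl)ethynyl group, the quinone methide carbon C7 and ring B (2,4-dihydroxyphenyl), while only C3 and C4 are CH. C7 carries a 4-hydroxyphenyl ring and the cyclohexadienone ring and is wedged between ring B and the alkyne, so every bond to C1, C2 or C6 must be made at a carbon with two ortho neighbours. The target has no stereocentre and no defined axis, so nothing needs to be controlled; the one stereocentre the route passes through is racemic and is erased on aromatisation. Three features set the order of events: the p-quinone methide, electrophilic at C7 with the ring B 2-hydroxyl close by; five phenols, among them an easily substituted resorcinol ring; and a diarylalkyne beside a benzylic alcohol, which can cycloisomerise under strong acid, base or soft metal salts. These argue for carrying C7 as an sp3 C–H (the leuco form), masking all phenols with one base-stable group, and generating the quinone methide last. The enabling feature is that leuco ring A, read at the dihydro level, is a 2-oxocyclohex-3-ene-1-carboxylate: C6 is the ketone, C5 the ester-bearing carbon, C3 and C4 two methylenes, and C1=C2 the alkene carrying the diarylmethyl group and ring B. That is the product of a Robinson annulation between a β-keto ester and an aryl vinyl ketone.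

## Retrosynthesis

**27 to 26.** The C7=C bond of the quinone methide is traced back to the C7–H bond of leuco compound 26. The alternative, dehydration of a triaryl carbinol, would require C7 to be oxygenated before ring A exists, which the annulation cannot accommodate. The forward step needs an oxidant that takes hydride from the doubly benzylic C7–H para to two phenols and touches nothing else.

**26 to 25 to 24.** The five phenols are masked as methoxymethyl (MOM) ethers and the CH2OH is traced to a methyl ester. MOM survives methoxide, hydride and palladium catalysis and is removed in one mild acid step. Reducing the ester before deprotection (24 to 25) keeps hydride away from five free phenols and keeps the acid step away from an ester that could lactonise onto the alkyne.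

**24 to 20 and 23.** The C6–C(sp) bond is cut to aryl triflate 20 and alkyne 23. This is preferred over building the alkyne from a C6 carbonyl because C6 leaves the annulation as a phenol oxygen, which is converted directly into a leaving group. The forward reaction is a Sonogashira coupling at a crowded triflate that the ortho ester activates.

**20 to 19 to 15.** No skeletal bond is cut. The triflate comes from salicylate 19, and 19 from cyclohexenone 15 by removal of two hydrogens. Because 15 is a β-keto ester, the dehydrogenation can be directed to the ester-bearing carbon by selenation.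

**15 to 8 and 12.** Two ring A bonds are cut: C4–C5 (Michael addition) and C1=C2 (aldol condensation). The neighbouring cuts, a biaryl coupling at C2 or an arylation at C7, would each form a bond at the most crowded site of an existing arene. The annulation instead makes the C1–C2 junction as a C=C bond from a ketone. The precursors are acyclic keto ester 8 and enone 12, each carrying its aryl groups and oxygens from the start. The forward reaction needs the correct enolate in each stage and a dehydration beside two bulky groups.

**8 to 5 to 2 and 3.** The C2–C3 bond of 8 is cut by Masamune homologation to acid 5. The C7–aryl bond of 5 is cut by rhodium-catalysed conjugate addition of boronic acid 3 to cinnamate 2, itself the MOM ether of 1. The two aryl groups on C7 are identical, so no stereocentre arises.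

**12 to 11 to 10 to 9.** The enone is traced through allylic alcohol 11 to aldehyde 10 (C–C bond to a vinyl Grignard reagent) and to 2,4-dihydroxybenzaldehyde 9. This neutral sequence is chosen over a Mannich route from the acetophenone, whose acidic conditions threaten the MOM ethers.

**23 to 22 to 21.** The alkyne carbon is added to aldehyde 22 by Ohira–Bestmann homologation; 22 is the MOM ether of 4-hydroxybenzaldehyde 21.

## Roads not taken

**Alternative 1: aryne alkynylation with benzophenone capture.**
- Cut: the C6–alkyne and C1–C7 bonds, in one flask.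
- Forward step: i-PrMgCl converts 2-iodoaryl sulfonate A2 into a 3-alkoxy aryne. The chloromagnesium acetylide of 23 adds at C6, and the resulting C1 arylmagnesium adds to diaryl ketone A3, giving triaryl carbinol A1.
- Merits: two of the most hindered bonds form together, the plan is convergent, and C7 arrives as a carbinol, so the quinone methide would form on acid deprotection without an oxidant. In that respect it is better than the chosen plan, which needs step 15.
- Weak points: the aryne is flanked on both sides, so regioselectivity rests on the inductive effect of the C2 ether against the bulk of the C5 side chain. A 2,6-disubstituted arylmagnesium must add to an electron-rich diaryl ketone. Ring B must still be attached at C2 (ether removal, triflation, Suzuki coupling) next to a triaryl carbinol. A2, with four contiguous substituents, needs its own multistep synthesis.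
- Comparison: the chosen plan sets a longer linear sequence and a late oxidation against this, but has no bond formation at a crowded arene carbon other than the slim alkyne.

**Alternative 2: all-intramolecular alkyne trimerisation.**
- Cut: C1–C2, C3–C4 and C5–C6.
- Forward step: RhCl(PPh3)3 cyclotrimerises triyne diester A5 to bis-lactone A4, closing ring A, the phthalide and the benzo[c]chromenone at once.
- Merits: it reaches a fully substituted ring A in fewer steps than the chosen plan. C3 and C4 come from the terminal alkyne carbons, and the ring B 2-oxygen and the C5 CH2O are protected as lactones.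
- Weak points: A5 is an unsymmetrical diester of acetylenedicarboxylic acid with an aryl ester, a strong Michael acceptor that is hard to make and keep. In A4, C7 and the future alkyne carbon are both lactone carbonyls on neighbouring carbons. One must accept two aryl nucleophiles, the second at a di-ortho-substituted diaryl ketone, while the other is homologated to the alkyne.
- Comparison: the chosen plan is longer, but C6, C5 and C7 are different functions from the outset (ketone, ester, diarylmethyl), so no such differentiation is needed.

**Alternative 3: anodic lactonisation to install the ring B 2-oxygen.**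
- Cut: the ring B C2–O bond.
- Forward step: constant-current electrolysis of biaryl acid A7 gives lactone A6.
- Merits: ring B enters as a simple para-oxygenated phenyl, which makes the biaryl coupling easier than any coupling in the chosen plan, and the C–H oxygenation needs no metal oxidant.
- Weak points: the attacked ring carries an electron-withdrawing pivaloyloxy group, and the aryl bromide must survive the cathode. A6 then needs the same double aryl addition to a hindered lactone as alternative 2, now beside an aryl bromide and two pivalates. A7 is itself a 1,2,3,4-tetrasubstituted benzoic acid, so the ring A problem is only moved.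
- Comparison: the chosen plan needs neither a biaryl coupling nor a late oxygenation, since ring B comes with both oxygens from 9.

Key step: step 7

Remark: boronic acid 3 is taken to be a purchasable reagent, and the open quinone methide written in the target SMILES is taken as the form to be isolated.

## Route

Step 1
Reactants: 1 methyl (2E)-3-(4-hydroxyphenyl)prop-2-enoate
Product: 2 methyl (2E)-3-[4-(methoxymethoxy)phenyl]prop-2-enoate
Conditions: MOMCl (1.5 equiv), i-Pr2NEt (2 equiv), CH2Cl2, 0 °C → rt
Reagents that add atoms: chloromethyl methyl ether, COCCl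
Why: O-alkylation of the phenol under amine base (MOM protection); the acrylate is inert and the E geometry is untouched.

Step 2
Reactants: 2 methyl (2E)-3-[4-(methoxymethoxy)phenyl]prop-2-enoate; 3 [4-(methoxymethoxy)phenyl]boronic acid
Product: 5 3,3-bis[4-(methoxymethoxy)phenyl]propanoic acid, via propanoate ester 4 (not isolated)
Conditions: 3 (2 equiv), [Rh(cod)Cl]2 (2.5 mol%), KOH (cat.), 1,4-dioxane/H2O, 80 °C; then LiOH, MeOH/H2O, 60 °C; cold dilute HCl to pH 4
Reagents that add atoms: lithium hydroxide, [Li+].[OH-]
Why: Hayashi–Miyaura 1,4-addition of an arylrhodium species (from 3 and the hydroxo complex that [Rh(cod)Cl]2 forms with KOH) to the cinnamate; the two aryl groups are identical, so no stereocentre forms, and saponification in the same flask lets acid–base extraction remove neutral by-products.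

Step 3
Reactants: 5 3,3-bis[4-(methoxymethoxy)phenyl]propanoic acid
Product: 8 methyl 5,5-bis[4-(methoxymethoxy)phenyl]-3-oxopentanoate, via acyl imidazole 6 (not isolated), via acylmalonate half ester 7 (not isolated)
Conditions: CDI (1.1 equiv), THF, rt; then KO2CCH2CO2Me, MgCl2, Et3N, THF/MeCN, rt → 50 °C; cold dilute HCl
Reagents that add atoms: potassium methyl malonate, COC(=O)CC(=O)[O-].[K+]
Why: Masamune–Brooks homologation: acyl imidazole 6 C-acylates the magnesium enolate of monomethyl malonate and acylmalonate 7 loses CO2; the conditions are neutral to weakly basic, so the MOM ethers are safe.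

Step 4
Reactants: 9 2,4-dihydroxybenzaldehyde
Product: 10 2,4-bis(methoxymethoxy)benzaldehyde
Conditions: MOMCl (3 equiv), i-Pr2NEt (4 equiv), CH2Cl2, 0 → 40 °C
Reagents that add atoms: chloromethyl methyl ether, COCCl
Why: double MOM protection; the hydrogen-bonded 2-hydroxyl needs the excess reagent and warming.

Step 5
Reactants: 10 2,4-bis(methoxymethoxy)benzaldehyde
Product: 11 1-[2,4-bis(methoxymethoxy)phenyl]prop-2-en-1-ol (racemic)
Conditions: CH2=CHMgBr (1.2 equiv), THF, −78 → 0 °C; sat. aq. NH4Cl
Reagents that add atoms: vinylmagnesium bromide, C=C[Mg]Br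
Why: Grignard 1,2-addition to the aldehyde; the new carbinol centre is racemic and is removed in the next step.

Step 6
Reactants: 11 1-[2,4-bis(methoxymethoxy)phenyl]prop-2-en-1-ol
Product: 12 1-[2,4-bis(methoxymethoxy)phenyl]prop-2-en-1-one
Conditions: activated MnO2 (excess), CH2Cl2, rt
Reagents that add atoms: none
Why: MnO2 oxidation of an allylic and benzylic alcohol under neutral conditions that neither cleave MOM ethers nor polymerise the enone; 12 is used at once.

Step 7
Reactants: 8 methyl 5,5-bis[4-(methoxymethoxy)phenyl]-3-oxopentanoate; 12 1-[2,4-bis(methoxymethoxy)phenyl]prop-2-en-1-one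
Product: 15 methyl 4-[2,4-bis(methoxymethoxy)phenyl]-3-{bis[4-(methoxymethoxy)phenyl]methyl}-2-oxocyclohex-3-ene-1-carboxylate (racemic), via Michael adduct 13 (not isolated), via ketol 14 (not isolated)
Conditions: NaOMe (0.2 equiv), MeOH/THF, 12 (1.0 equiv) added slowly, 0 °C → rt; then NaOMe (2 equiv), 3 Å molecular sieves, MeOH, 65 °C; AcOH
Reagents that add atoms: none
Why: Catalytic methoxide deprotonates only the carbon between the two carbonyls of 8, which adds to enone 12 to give 1,5-diketone 13 (the C4–C5 bond of ring A). With more base and heat, reversible proton transfer exposes the enolate of the methylene next to the diarylmethyl group, which attacks the aryl ketone to give ketol 14, and E1cB loss of water gives the conjugated enone 15 (the C1=C2 bond). The closest known reaction type is the Robinson annulation of β-keto esters with aryl vinyl ketones or chalcones to Hagemann-ester-type 2-oxocyclohex-3-ene-1-carboxylates. Ring A closes in a 6-(enolexo)-exo-trig aldol addition. The ester-bearing carbon of 15 is the only stereocentre left; it is epimerisable, uncontrolled and racemic, and it vanishes in step 8, while the ketol centres of 14 are lost on dehydration. The step needs regiocontrol in both enolate reactions: the Michael stage is secured by the far higher acidity of the doubly activated carbon, and the aldol stage by ring size, since the enolate of the aryl ketone could only close a four-membered ring. Slow addition of one equivalent of 12 suppresses a second Michael addition, methoxide matches the methyl ester, the sieves hold back the water that would saponify and decarboxylate the keto ester, and the absence of acid keeps all four MOM ethers. Any β,γ-alkene isomer formed alongside 15 is at the same oxidation level and converges on 19 in step 8.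

Step 8
Reactants: 15 methyl 4-[2,4-bis(methoxymethoxy)phenyl]-3-{bis[4-(methoxymethoxy)phenyl]methyl}-2-oxocyclohex-3-ene-1-carboxylate
Product: 19 methyl 4-[2,4-bis(methoxymethoxy)phenyl]-3-{bis[4-(methoxymethoxy)phenyl]methyl}-2-hydroxybenzoate, via selenide 16 (not isolated), via selenoxide 17 (not isolated), via dienone tautomer 18 (not isolated)
Conditions: PhSeCl (1.1 equiv), pyridine, CH2Cl2, 0 °C → rt; then 30% H2O2 (excess), 0 °C → rt
Reagents that add atoms: none
Why: Selenation and selenoxide syn-elimination of a β-dicarbonyl compound: the enol of the keto ester is selenated at the ester-bearing carbon, oxidation gives selenoxide 17, which can only eliminate towards the ring CH2, and the cross-conjugated dienone 18 is the keto tautomer of phenol 19 and enolises to it; MOM ethers and the triarylmethane C–H are untouched.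

Step 9
Reactants: 19 methyl 4-[2,4-bis(methoxymethoxy)phenyl]-3-{bis[4-(methoxymethoxy)phenyl]methyl}-2-hydroxybenzoate
Product: 20 methyl 4-[2,4-bis(methoxymethoxy)phenyl]-3-{bis[4-(methoxymethoxy)phenyl]methyl}-2-{[(trifluoromethyl)sulfonyl]oxy}benzoate
Conditions: Tf2O (1.3 equiv), pyridine, CH2Cl2, 0 °C → rt
Reagents that add atoms: trifluoromethanesulfonic anhydride, O=S(=O)(OS(=O)(=O)C(F)(F)F)C(F)(F)F
Why: O-triflation of the salicylate phenol; the hydrogen bond to the ester and the flanking groups slow it, hence the excess of anhydride, and pyridine keeps the medium basic for the MOM ethers.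

Step 10
Reactants: 21 4-hydroxybenzaldehyde
Product: 22 4-(methoxymethoxy)benzaldehyde
Conditions: MOMCl (1.5 equiv), i-Pr2NEt (2 equiv), CH2Cl2, 0 °C → rt
Reagents that add atoms: chloromethyl methyl ether, COCCl
Why: MOM protection of the phenol, as in step 1.

Step 11
Reactants: 22 4-(methoxymethoxy)benzaldehyde
Product: 23 1-ethynyl-4-(methoxymethoxy)benzene
Conditions: dimethyl (1-diazo-2-oxopropyl)phosphonate (1.2 equiv), K2CO3 (2 equiv), MeOH, rt
Reagents that add atoms: dimethyl (1-diazo-2-oxopropyl)phosphonate, CC(=O)C(=[N+]=[N-])P(=O)(OC)OC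
Why: Ohira–Bestmann (Seyferth–Gilbert) homologation: methanolysis of the reagent releases the anion of dimethyl (diazomethyl)phosphonate, which adds to the aldehyde; loss of phosphate and nitrogen with a 1,2-hydrogen shift gives the terminal alkyne, and MOM is stable to K2CO3 in methanol.

Step 12
Reactants: 20 methyl 4-[2,4-bis(methoxymethoxy)phenyl]-3-{bis[4-(methoxymethoxy)phenyl]methyl}-2-{[(trifluoromethyl)sulfonyl]oxy}benzoate; 23 1-ethynyl-4-(methoxymethoxy)benzene
Product: 24 methyl 4-[2,4-bis(methoxymethoxy)phenyl]-3-{bis[4-(methoxymethoxy)phenyl]methyl}-2-{[4-(methoxymethoxy)phenyl]ethynyl}benzoate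
Conditions: Pd(PPh3)2Cl2 (5 mol%), CuI (10 mol%), Et3N, DMF (degassed), 23 added slowly, 70 °C
Reagents that add atoms: none
Why: Sonogashira coupling: zerovalent palladium formed in the flask inserts into the C–OTf bond, which the ortho ester activates, and the copper acetylide of 23 transmetalates; the linear alkyne is the smallest carbon partner that can enter between the ester and the diarylmethyl group.

Step 13
Reactants: 24 methyl 4-[2,4-bis(methoxymethoxy)phenyl]-3-{bis[4-(methoxymethoxy)phenyl]methyl}-2-{[4-(methoxymethoxy)phenyl]ethynyl}benzoate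
Product: 25 [4-[2,4-bis(methoxymethoxy)phenyl]-3-{bis[4-(methoxymethoxy)phenyl]methyl}-2-{[4-(methoxymethoxy)phenyl]ethynyl}phenyl]methanol
Conditions: i-Bu2AlH (2.5 equiv), CH2Cl2, −78 → −20 °C; aq. potassium sodium tartrate
Reagents that add atoms: none
Why: i-Bu2AlH reduction of the ester to the primary alcohol at low temperature, where the diarylalkyne and the MOM ethers are inert; reducing before deprotection spares hydride that five phenols would consume.

Step 14
Reactants: 25 [4-[2,4-bis(methoxymethoxy)phenyl]-3-{bis[4-(methoxymethoxy)phenyl]methyl}-2-{[4-(methoxymethoxy)phenyl]ethynyl}phenyl]methanol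
Product: 26 4-{2-[bis(4-hydroxyphenyl)methyl]-4-(hydroxymethyl)-3-[(4-hydroxyphenyl)ethynyl]phenyl}benzene-1,3-diol
Conditions: HCl (1.25 M in MeOH), MeOH/THF, 40 °C, argon
Reagents that add atoms: none
Why: Acid-catalysed transacetalisation of the five aryl MOM ethers to the solvent methanol, which captures each methoxymethyl unit as dimethoxymethane before it can alkylate the resorcinol ring; the ring A benzylic alcohol is not activated enough to etherify under these mild conditions, and argon keeps the leuco compound from early oxidation.

Step 15
Reactants: 26 4-{2-[bis(4-hydroxyphenyl)methyl]-4-(hydroxymethyl)-3-[(4-hydroxyphenyl)ethynyl]phenyl}benzene-1,3-diol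
Product: 27 selaginellin F, 4-{[2',4'-dihydroxy-4-(hydroxymethyl)-3-[(4-hydroxyphenyl)ethynyl]biphenyl-2-yl](4-hydroxyphenyl)methylidene}cyclohexa-2,5-dien-1-one
Conditions: DDQ (1.0 equiv), THF, 0 °C
Reagents that add atoms: none
Why: Quinone dehydrogenation of a 4-hydroxytriarylmethane (leuco form) to the fuchsone: hydride leaves the doubly benzylic C7–H para to two phenols and the carbenium loses a phenolic proton; the two hydroxyphenyl rings on C7 are equivalent, so one product is possible, and no other C–H in 26 is activated by a para hydroxyl.

## Compound list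

1 | methyl (2E)-3-(4-hydroxyphenyl)prop-2-enoate | COC(=O)/C=C/c1ccc(O)cc1 | starting material
2 | methyl (2E)-3-[4-(methoxymethoxy)phenyl]prop-2-enoate | COCOc1ccc(/C=C/C(=O)OC)cc1 | intermediate
3 | [4-(methoxymethoxy)phenyl]boronic acid | COCOc1ccc(B(O)O)cc1 | starting material
4 | methyl 3,3-bis[4-(methoxymethoxy)phenyl]propanoate | COC(=O)CC(c1ccc(OCOC)cc1)c1ccc(OCOC)cc1 | intermediate
5 | 3,3-bis[4-(methoxymethoxy)phenyl]propanoic acid | OC(=O)CC(c1ccc(OCOC)cc1)c1ccc(OCOC)cc1 | intermediate
6 | 1-(1H-imidazol-1-yl)-3,3-bis[4-(methoxymethoxy)phenyl]propan-1-one | O=C(CC(c1ccc(OCOC)cc1)c1ccc(OCOC)cc1)n1ccnc1 | intermediate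
7 | 2-(methoxycarbonyl)-5,5-bis[4-(methoxymethoxy)phenyl]-3-oxopentanoic acid (present as its magnesium chelate) | COC(=O)C(C(=O)O)C(=O)CC(c1ccc(OCOC)cc1)c1ccc(OCOC)cc1 | intermediate
8 | methyl 5,5-bis[4-(methoxymethoxy)phenyl]-3-oxopentanoate | COC(=O)CC(=O)CC(c1ccc(OCOC)cc1)c1ccc(OCOC)cc1 | intermediate
9 | 2,4-dihydroxybenzaldehyde | O=Cc1ccc(O)cc1O | starting material
10 | 2,4-bis(methoxymethoxy)benzaldehyde | COCOc1ccc(C=O)c(OCOC)c1 | intermediate
11 | 1-[2,4-bis(methoxymethoxy)phenyl]prop-2-en-1-ol (racemic) | C=CC(O)c1ccc(OCOC)cc1OCOC | intermediate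
12 | 1-[2,4-bis(methoxymethoxy)phenyl]prop-2-en-1-one | C=CC(=O)c1ccc(OCOC)cc1OCOC | intermediate
13 | methyl 2-{3-[2,4-bis(methoxymethoxy)phenyl]-3-oxopropyl}-5,5-bis[4-(methoxymethoxy)phenyl]-3-oxopentanoate (racemic) | COC(=O)C(CCC(=O)c1ccc(OCOC)cc1OCOC)C(=O)CC(c1ccc(OCOC)cc1)c1ccc(OCOC)cc1 | intermediate
14 | methyl 4-[2,4-bis(methoxymethoxy)phenyl]-3-{bis[4-(methoxymethoxy)phenyl]methyl}-4-hydroxy-2-oxocyclohexane-1-carboxylate (racemic mixture of diastereomers) | COC(=O)C1CCC(O)(c2ccc(OCOC)cc2OCOC)C(C(c2ccc(OCOC)cc2)c2ccc(OCOC)cc2)C1=O | intermediate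
15 | methyl 4-[2,4-bis(methoxymethoxy)phenyl]-3-{bis[4-(methoxymethoxy)phenyl]methyl}-2-oxocyclohex-3-ene-1-carboxylate (racemic) | COC(=O)C1CCC(c2ccc(OCOC)cc2OCOC)=C(C(c2ccc(OCOC)cc2)c2ccc(OCOC)cc2)C1=O | intermediate
16 | methyl 4-[2,4-bis(methoxymethoxy)phenyl]-3-{bis[4-(methoxymethoxy)phenyl]methyl}-2-oxo-1-(phenylselanyl)cyclohex-3-ene-1-carboxylate (racemic) | COC(=O)C1([Se]c2ccccc2)CCC(c2ccc(OCOC)cc2OCOC)=C(C(c2ccc(OCOC)cc2)c2ccc(OCOC)cc2)C1=O | intermediate
17 | methyl 1-(benzeneseleninyl)-4-[2,4-bis(methoxymethoxy)phenyl]-3-{bis[4-(methoxymethoxy)phenyl]methyl}-2-oxocyclohex-3-ene-1-carboxylate (mixture of stereoisomers) | COC(=O)C1([Se](=O)c2ccccc2)CCC(c2ccc(OCOC)cc2OCOC)=C(C(c2ccc(OCOC)cc2)c2ccc(OCOC)cc2)C1=O | intermediate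
18 | methyl 4-[2,4-bis(methoxymethoxy)phenyl]-5-{bis[4-(methoxymethoxy)phenyl]methyl}-6-oxocyclohexa-1,4-diene-1-carboxylate | COC(=O)C1=CCC(c2ccc(OCOC)cc2OCOC)=C(C(c2ccc(OCOC)cc2)c2ccc(OCOC)cc2)C1=O | intermediate
19 | methyl 4-[2,4-bis(methoxymethoxy)phenyl]-3-{bis[4-(methoxymethoxy)phenyl]methyl}-2-hydroxybenzoate | COC(=O)c1ccc(-c2ccc(OCOC)cc2OCOC)c(C(c2ccc(OCOC)cc2)c2ccc(OCOC)cc2)c1O | intermediate
20 | methyl 4-[2,4-bis(methoxymethoxy)phenyl]-3-{bis[4-(methoxymethoxy)phenyl]methyl}-2-{[(trifluoromethyl)sulfonyl]oxy}benzoate | COC(=O)c1ccc(-c2ccc(OCOC)cc2OCOC)c(C(c2ccc(OCOC)cc2)c2ccc(OCOC)cc2)c1OS(=O)(=O)C(F)(F)F | intermediate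
21 | 4-hydroxybenzaldehyde | O=Cc1ccc(O)cc1 | starting material
22 | 4-(methoxymethoxy)benzaldehyde | COCOc1ccc(C=O)cc1 | intermediate
23 | 1-ethynyl-4-(methoxymethoxy)benzene | C#Cc1ccc(OCOC)cc1 | intermediate
24 | methyl 4-[2,4-bis(methoxymethoxy)phenyl]-3-{bis[4-(methoxymethoxy)phenyl]methyl}-2-{[4-(methoxymethoxy)phenyl]ethynyl}benzoate | COC(=O)c1ccc(-c2ccc(OCOC)cc2OCOC)c(C(c2ccc(OCOC)cc2)c2ccc(OCOC)cc2)c1C#Cc1ccc(OCOC)cc1 | intermediate
25 | [4-[2,4-bis(methoxymethoxy)phenyl]-3-{bis[4-(methoxymethoxy)phenyl]methyl}-2-{[4-(methoxymethoxy)phenyl]ethynyl}phenyl]methanol | OCc1ccc(-c2ccc(OCOC)cc2OCOC)c(C(c2ccc(OCOC)cc2)c2ccc(OCOC)cc2)c1C#Cc1ccc(OCOC)cc1 | intermediate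
26 | 4-{2-[bis(4-hydroxyphenyl)methyl]-4-(hydroxymethyl)-3-[(4-hydroxyphenyl)ethynyl]phenyl}benzene-1,3-diol | OCc1ccc(-c2ccc(O)cc2O)c(C(c2ccc(O)cc2)c2ccc(O)cc2)c1C#Cc1ccc(O)cc1 | intermediate
27 | selaginellin F, 4-{[2',4'-dihydroxy-4-(hydroxymethyl)-3-[(4-hydroxyphenyl)ethynyl]biphenyl-2-yl](4-hydroxyphenyl)methylidene}cyclohexa-2,5-dien-1-one | O=C1C=CC(=C(c2ccc(O)cc2)c2c(-c3ccc(O)cc3O)ccc(CO)c2C#Cc2ccc(O)cc2)C=C1 | target

## Step count and least certain steps

Total step count: 15. Longest linear sequence: 10 steps (steps 1, 2, 3, 7, 8, 9, 12, 13, 14, 15).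

**Step 7 (key step).** The most likely failure is stalling after the Michael addition. The aldol addition to a hindered, electron-rich aryl ketone is slow and reversible, and dehydration beside the diarylmethyl group and ring B may not pull it through. Prolonged heating then favours retro-Michael cleavage, polymerisation of the enone and saponification with decarboxylation of the keto ester by the water released.

Fallback: this sets out from 8 and replaces the aldol closure by a Claisen closure with a strong driving force. Methyl acrylate and NaOMe in MeOH should give dimethyl 2-{3,3-bis[4-(methoxymethoxy)phenyl]propanoyl}pentanedioate F1 as the Michael adduct. The methylene next to the diarylmethyl group then acylates on the side-chain ester to give methyl 3-{bis[4-(methoxymethoxy)phenyl]methyl}-2,4-dioxocyclohexane-1-carboxylate F2 in the form of its dione enolate. Dehydrogenation through the dianion (LiN(i-Pr)2, PhSeBr at the ester-bearing carbon, then H2O2) should give methyl 3-{bis[4-(methoxymethoxy)phenyl]methyl}-2,4-dihydroxybenzoate F3 after tautomerisation. Tf2O and pyridine at −20 °C should sulfonylate only the 4-hydroxyl, since the 2-hydroxyl is hydrogen-bonded to the ester, giving methyl 3-{bis[4-(methoxymethoxy)phenyl]methyl}-2-hydroxy-4-{[(trifluoromethyl)sulfonyl]oxy}benzoate F4 as the coupling partner. Suzuki–Miyaura coupling of this triflate with [2,4-bis(methoxymethoxy)phenyl]boronic acid F5 under Pd(OAc)2, SPhos and K3PO4 returns to the route at 19. The price is two more steps and a crowded biaryl coupling, which the main route avoids.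

**Step 8.** Selenation may be diverted to the electron-rich ring B or to the vinylogous position of the enone, and the selenoxide may decompose by paths other than syn-elimination.

Fallback: this sets out from 15. NaH then N-bromosuccinimide in THF at 0 °C should brominate the sodium enolate at the ester-bearing carbon to give methyl 1-bromo-4-[2,4-bis(methoxymethoxy)phenyl]-3-{bis[4-(methoxymethoxy)phenyl]methyl}-2-oxocyclohex-3-ene-1-carboxylate F6 as a tertiary bromide. DBU then effects base-induced dehydrobromination to dienone 18, which tautomerises, returning to the route at 19.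

**Step 12.** Oxidative addition and transmetalation at a triflate flanked by the ester and the diarylmethyl group may be slow. Copper-mediated homocoupling of 23 and hydrolysis of the triflate back to 19 could then overtake the cross-coupling.

Fallback: this sets out from 20 and builds the alkyne from the other end. Sonogashira coupling with the small ethynyltrimethylsilane should give methyl 4-[2,4-bis(methoxymethoxy)phenyl]-3-{bis[4-(methoxymethoxy)phenyl]methyl}-2-[(trimethylsilyl)ethynyl]benzoate F7 at the crowded position. K2CO3 in MeOH should then remove the silyl group and give methyl 4-[2,4-bis(methoxymethoxy)phenyl]-3-{bis[4-(methoxymethoxy)phenyl]methyl}-2-ethynylbenzoate F8 as a terminal alkyne. A second Sonogashira coupling of this alkyne with 1-iodo-4-(methoxymethoxy)benzene F9 then returns to the route at 24; this aryl iodide is unhindered and reactive.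

**Step 14.** Methoxymethyl cations or formaldehyde may be captured by the resorcinol ring B (hydroxymethylation or methylene bridging). The CH2OH oxygen may add to the protonated alkyne or be etherified by methanol, and the hindered ortho MOM ether may cleave incompletely.

Fallback: this sets out from 25 and replaces protic solvolysis by Lewis acid and thiol exchange in an aprotic medium. ZnBr2 and n-PrSH in CH2Cl2 at 0 °C transfer each methoxymethyl unit to sulfur, with no protic acid and no methanol present. It returns to the route at 26 and makes no new compound.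

**Step 15.** The free pentaphenol may be oxidised unselectively (phenoxyl coupling at ring B, further oxidation of the product). Nucleophiles, including the ring B 2-hydroxyl, may add to the new quinone methide, and the reduced quinone may be hard to separate.

Fallback: this sets out from 25 and reverses the order of oxidation and deprotection. DDQ in wet CH2Cl2 should abstract hydride from C7 while the phenols are still masked and give, after water capture, [4-[2,4-bis(methoxymethoxy)phenyl]-3-{hydroxybis[4-(methoxymethoxy)phenyl]methyl}-2-{[4-(methoxymethoxy)phenyl]ethynyl}phenyl]methanol F10 as a triaryl carbinol. Methanolic HCl then removes the five MOM groups; the triaryl carbinol ionises and loses water to the quinone methide, returning to the route at 27 without passing through 26.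

## Further compounds

F1 | step 7 | dimethyl 2-{3,3-bis[4-(methoxymethoxy)phenyl]propanoyl}pentanedioate | COC(=O)CCC(C(=O)OC)C(=O)CC(c1ccc(OCOC)cc1)c1ccc(OCOC)cc1
F2 | step 7 | methyl 3-{bis[4-(methoxymethoxy)phenyl]methyl}-2,4-dioxocyclohexane-1-carboxylate | COC(=O)C1CCC(=O)C(C(c2ccc(OCOC)cc2)c2ccc(OCOC)cc2)C1=O
F3 | step 7 | methyl 3-{bis[4-(methoxymethoxy)phenyl]methyl}-2,4-dihydroxybenzoate | COC(=O)c1ccc(O)c(C(c2ccc(OCOC)cc2)c2ccc(OCOC)cc2)c1O
F4 | step 7 | methyl 3-{bis[4-(methoxymethoxy)phenyl]methyl}-2-hydroxy-4-{[(trifluoromethyl)sulfonyl]oxy}benzoate | COC(=O)c1ccc(OS(=O)(=O)C(F)(F)F)c(C(c2ccc(OCOC)cc2)c2ccc(OCOC)cc2)c1O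
F5 | step 7 | [2,4-bis(methoxymethoxy)phenyl]boronic acid | COCOc1ccc(B(O)O)c(OCOC)c1
F6 | step 8 | methyl 1-bromo-4-[2,4-bis(methoxymethoxy)phenyl]-3-{bis[4-(methoxymethoxy)phenyl]methyl}-2-oxocyclohex-3-ene-1-carboxylate | COC(=O)C1(Br)CCC(c2ccc(OCOC)cc2OCOC)=C(C(c2ccc(OCOC)cc2)c2ccc(OCOC)cc2)C1=O
F7 | step 12 | methyl 4-[2,4-bis(methoxymethoxy)phenyl]-3-{bis[4-(methoxymethoxy)phenyl]methyl}-2-[(trimethylsilyl)ethynyl]benzoate | COC(=O)c1ccc(-c2ccc(OCOC)cc2OCOC)c(C(c2ccc(OCOC)cc2)c2ccc(OCOC)cc2)c1C#C[Si](C)(C)C
F8 | step 12 | methyl 4-[2,4-bis(methoxymethoxy)phenyl]-3-{bis[4-(methoxymethoxy)phenyl]methyl}-2-ethynylbenzoate | COC(=O)c1ccc(-c2ccc(OCOC)cc2OCOC)c(C(c2ccc(OCOC)cc2)c2ccc(OCOC)cc2)c1C#C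
F9 | step 12 | 1-iodo-4-(methoxymethoxy)benzene | COCOc1ccc(I)cc1
F0 | step 14 | none | none
F10 | step 15 | [4-[2,4-bis(methoxymethoxy)phenyl]-3-{hydroxybis[4-(methoxymethoxy)phenyl]methyl}-2-{[4-(methoxymethoxy)phenyl]ethynyl}phenyl]methanol | OCc1ccc(-c2ccc(OCOC)cc2OCOC)c(C(O)(c2ccc(OCOC)cc2)c2ccc(OCOC)cc2)c1C#Cc1ccc(OCOC)cc1
A1 | alternative 1 | {2-[(4-methoxybenzyl)oxy]-5-[(methoxymethoxy)methyl]-6-{[4-(methoxymethoxy)phenyl]ethynyl}phenyl}bis[4-(methoxymethoxy)phenyl]methanol | COCOCc1ccc(OCc2ccc(OC)cc2)c(C(O)(c2ccc(OCOC)cc2)c2ccc(OCOC)cc2)c1C#Cc1ccc(OCOC)cc1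
A2 | alternative 1 | 2-iodo-6-[(4-methoxybenzyl)oxy]-3-[(methoxymethoxy)methyl]phenyl 4-chlorobenzenesulfonate | COCOCc1ccc(OCc2ccc(OC)cc2)c(OS(=O)(=O)c2ccc(Cl)cc2)c1I
A3 | alternative 1 | bis[4-(methoxymethoxy)phenyl]methanone | COCOc1ccc(C(=O)c2ccc(OCOC)cc2)cc1
A4 | alternative 2 | 3-(methoxymethoxy)-6H-benzo[c]chromen-6-one with a fused γ-lactone (carbonyl on C7, OCH2 on C8) | O=C1OCc2ccc3-c4ccc(OCOC)cc4OC(=O)c3c21
A5 | alternative 2 | 2-ethynyl-5-(methoxymethoxy)phenyl prop-2-yn-1-yl but-2-ynedioate | C#CCOC(=O)C#CC(=O)Oc1cc(OCOC)ccc1C#C
A6 | alternative 3 | 7-bromo-6-oxo-8-[(pivaloyloxy)methyl]-6H-benzo[c]chromen-3-yl pivalate | O=C1Oc2cc(OC(=O)C(C)(C)C)ccc2-c2ccc(COC(=O)C(C)(C)C)c(Br)c21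
A7 | alternative 3 | 2-bromo-3-[(pivaloyloxy)methyl]-6-[4-(pivaloyloxy)phenyl]benzoic acid | OC(=O)c1c(Br)c(COC(=O)C(C)(C)C)ccc1-c1ccc(OC(=O)C(C)(C)C)cc1
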